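**Retrosynthetic overview**
- Feature: indole C2 bears only H and indole C3 bears only oxazole C5. The five-membered ring of the indole is therefore cut at C2–C3, so that C3 becomes a CH2 between the arene and oxazole C5, and C2 becomes the carbon of an isocyanide on N1.
- Ahead of that cut, the oxazole C2–pyrrole C2 bond is disconnected (site-selective Suzuki coupling on a 2,4-diiodooxazole). Both iodines are traced to lithiation/iodination of an oxazole that is free at C2 and C4.
- The isocyanide is traced to a nitro group (reduction, formylation, dehydration). The CH2–oxazole C5 bond is traced to a benzylic bromide and an oxazol-5-ylboronate whose C2 is blocked by i-Pr3Si.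
- Ring order: the benzene, oxazole and pyrrole rings are bought intact, and the five-membered ring of the indole is the only ring formed.

Key step: step 6

Assumption: the target has no stereocentre and no configured double bond, so nothing has to be controlled in that respect. The nitrotoluene, the oxazolylboronate and the pyrrolylboronic acid are taken as purchasable.

Step 1
Reactants: 1 5-bromo-1-methoxy-2-methyl-3-nitrobenzene
Product: 2 5-bromo-2-(bromomethyl)-1-methoxy-3-nitrobenzene
Conditions: NBS (1.1 equiv), AIBN (cat), PhCF3, reflux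
Reagents that add atoms: N-bromosuccinimide, O=C1CCC(=O)N1Br
Why: Wohl–Ziegler radical bromination, in which the methyl group holds the only benzylic C–H bonds, the nitro and bromo groups deactivate the ring toward ionic bromination, and the two ortho substituents slow a second bromination.

Step 2
Reactants: 2 5-bromo-2-(bromomethyl)-1-methoxy-3-nitrobenzene; 3 5-(4,4,5,5-tetramethyl-1,3,2-dioxaborolan-2-yl)-2-(triisopropylsilyl)-1,3-oxazole
Product: 4 5-[(4-bromo-2-methoxy-6-nitrophenyl)methyl]-2-(triisopropylsilyl)-1,3-oxazole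
Conditions: Pd(PPh3)4 (5 mol %), K3PO4, 1,4-dioxane/H2O (10:1), 60 °C, 1.0 equiv of 3
Reagents that add atoms: none
Why: Suzuki–Miyaura sp3–sp2 coupling, in which zerovalent palladium inserts into the benzylic C–Br bond by an SN2-type path faster than into the aryl C–Br bond, so that one equivalent of boronate at moderate temperature should form only the CH2–C5(oxazole) bond while the C2 silyl group tolerates aqueous base.

Step 3
Reactants: 4 5-[(4-bromo-2-methoxy-6-nitrophenyl)methyl]-2-(triisopropylsilyl)-1,3-oxazole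
Product: 5 5-bromo-3-methoxy-2-{[2-(triisopropylsilyl)-1,3-oxazol-5-yl]methyl}aniline
Conditions: H2 (1 atm), 5% Pt/C (sulfided), EtOAc, rt
Reagents that add atoms: none
Why: Chemoselective catalytic hydrogenation of a halonitroarene, in which sulfided platinum reduces NO2 to NH2 without hydrogenolysis of the aryl bromide and the neutral, water-poor medium spares the acid-labile C2–Si bond.

Step 4
Reactants: 5 5-bromo-3-methoxy-2-{[2-(triisopropylsilyl)-1,3-oxazol-5-yl]methyl}aniline
Product: 6 N-(5-bromo-3-methoxy-2-{[2-(triisopropylsilyl)-1,3-oxazol-5-yl]methyl}phenyl)formamide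
Conditions: acetic formic anhydride, THF, 0 °C to rt
Reagents that add atoms: acetic formic anhydride, CC(=O)OC=O
Why: N-Formylation with a mixed anhydride, in which the aniline attacks the less hindered and more electrophilic formyl carbonyl at low temperature and only weak acetic acid is released, which the C2–Si bond tolerates.

Step 5
Reactants: 6 N-(5-bromo-3-methoxy-2-{[2-(triisopropylsilyl)-1,3-oxazol-5-yl]methyl}phenyl)formamide
Product: 7 5-[(4-bromo-2-isocyano-6-methoxyphenyl)methyl]-2-(triisopropylsilyl)-1,3-oxazole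
Conditions: POCl3, Et3N (excess), CH2Cl2, −20 to 0 °C
Reagents that add atoms: none
Why: Formamide dehydration with POCl3 and a tertiary amine (the standard isocyanide synthesis), in which O-phosphorylation and twofold loss of HX give the isocyanide and the excess Et3N keeps the medium basic so that the C2–Si bond and the isocyanide both survive.

Step 6
Reactants: 7 5-[(4-bromo-2-isocyano-6-methoxyphenyl)methyl]-2-(triisopropylsilyl)-1,3-oxazole
Product: 11 6-bromo-4-methoxy-3-[2-(triisopropylsilyl)-1,3-oxazol-5-yl]-1H-indole, via benzylic organolithium 8 (not isolated), via 2-lithio-3H-indole 9 (not isolated), via N-lithioindole 10 (not isolated)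
Conditions: LiN(i-Pr)2 (1.3 equiv), THF, −78 °C, slow addition of 7 to the base; −78 to 0 °C; sat aq NH4Cl
Reagents that add atoms: none
Why: LiN(i-Pr)2 removes a proton from the CH2 group, whose carbanion 8 is delocalised into both the isocyano-substituted arene and the oxazole, and the slow addition of 7 to the base keeps unreacted isocyanide away from 8. The carbanion carbon (future C3) adds to the isocyanide carbon (future C2), so that the C2–C3 bond forms and the five-membered ring of the indole closes in a 5-endo-dig mode to imidoyllithium 9. A proton shift from C3 to C2, relayed by the HN(i-Pr)2 set free, aromatises 9 to N-lithioindole 10, which makes the sequence irreversible, and NH4Cl then protonates N1. The closest known reaction type is the Ito–Saegusa indole synthesis, the cyclisation of ortho-(lithiomethyl)aryl isocyanides to 3-substituted indoles. No stereocentre remains, since the sp3 C3 of 9 is erased on aromatisation, and the closure has no regiochemical alternative because the arene pattern is fixed by 1. The selectivity needed is the site of deprotonation, secured by the i-Pr3Si block at oxazole C2, by the much lower acidity of oxazole C4–H and of the arene C–H between OMe and Br, and by the negative charge of 8, 9 and 10 that opposes a second metalation, while the small excess of base and the limit of 0 °C guard the aryl bromide against elimination to an aryne.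

Step 7
Reactants: 11 6-bromo-4-methoxy-3-[2-(triisopropylsilyl)-1,3-oxazol-5-yl]-1H-indole
Product: 12 6-bromo-4-methoxy-3-(1,3-oxazol-5-yl)-1H-indole
Conditions: 1 M aq HCl, THF, rt
Reagents that add atoms: none
Why: Protodesilylation of a 2-silyloxazole, in which protonation at N3 turns C2 into an ylide-type leaving group for attack of water at silicon, so that dilute acid at room temperature frees C2–H without touching the aryl bromide, the methyl ether or the indole.

Step 8
Reactants: 12 6-bromo-4-methoxy-3-(1,3-oxazol-5-yl)-1H-indole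
Product: 14 6-bromo-4-methoxy-3-(1,3-oxazol-5-yl)-1-(triisopropylsilyl)indole, via sodium indolide 13 (not isolated)
Conditions: NaH (1.1 equiv), THF, 0 °C; i-Pr3SiCl, 0 °C to rt
Reagents that add atoms: chlorotriisopropylsilane, CC(C)[Si](Cl)(C(C)C)C(C)C
Why: N-Silylation of an indolide, in which NaH removes only the N–H proton (far more acidic than oxazole C2–H) and nitrogen anion 13 attacks i-Pr3SiCl to install a group that survives amide bases and aqueous carbonate and falls to fluoride.

Step 9
Reactants: 14 6-bromo-4-methoxy-3-(1,3-oxazol-5-yl)-1-(triisopropylsilyl)indole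
Product: 17 6-bromo-3-(4-iodo-1,3-oxazol-5-yl)-4-methoxy-1-(triisopropylsilyl)indole, via lithium isocyanoenolate 15 (not isolated), via iodo isocyano ketone 16 (not isolated)
Conditions: LiN(SiMe3)2 (1.2 equiv), THF/DMPU, −78 °C; I2 (1.2 equiv), −78 °C
Reagents that add atoms: iodine, [I][I]
Why: Known C4-iodination of 5-substituted oxazoles by way of C2 metalation, in which deprotonation at C2 is followed by ring opening, the polar cosolvent DMPU shifts the equilibrium to isocyanoenolate 15, iodine is taken up at the enolate carbon to give 16, and enolisation followed by attack of oxygen on the isocyanide carbon re-forms the ring as the 4-iodooxazole, while the bulky N-silyl group keeps the base away from indole C2 and C7.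

Step 10
Reactants: 17 6-bromo-3-(4-iodo-1,3-oxazol-5-yl)-4-methoxy-1-(triisopropylsilyl)indole
Product: 19 6-bromo-3-(2,4-diiodo-1,3-oxazol-5-yl)-4-methoxy-1-(triisopropylsilyl)indole, via 2-lithio-4-iodooxazole 18 (not isolated)
Conditions: LiN(SiMe3)2 (1.2 equiv), THF, −78 °C; I2 (1.2 equiv), −78 °C
Reagents that add atoms: iodine, [I][I]
Why: Deprotonation–iodination at oxazole C2, now the only acidic C–H, in which LiN(SiMe3)2 metalates C2 to 18 without halogen–metal exchange at the C4 iodide or the aryl bromide, and iodine is delivered to C2 because C4 is already substituted.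

Step 11
Reactants: 19 6-bromo-3-(2,4-diiodo-1,3-oxazol-5-yl)-4-methoxy-1-(triisopropylsilyl)indole; 20 [1-(tert-butoxycarbonyl)pyrrol-2-yl]boronic acid
Product: 21 tert-butyl 2-{5-[6-bromo-4-methoxy-1-(triisopropylsilyl)indol-3-yl]-4-iodo-1,3-oxazol-2-yl}pyrrole-1-carboxylate
Conditions: Pd(PPh3)4 (5 mol %), 2 M aq Na2CO3, 1,4-dioxane, 60 °C, 1.1 equiv of 20
Reagents that add atoms: none
Why: Site-selective Suzuki–Miyaura coupling, in which zerovalent palladium should insert first into the carbon–iodine bond at oxazole C2 (between O and N, unhindered), whereas the C4 iodide is shielded by the neighbouring 4-methoxy-1-silylindol-3-yl group and the aryl bromide is intrinsically slower than either iodide.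

Step 12
Reactants: 21 tert-butyl 2-{5-[6-bromo-4-methoxy-1-(triisopropylsilyl)indol-3-yl]-4-iodo-1,3-oxazol-2-yl}pyrrole-1-carboxylate
Product: 23 6-bromo-3-[4-iodo-2-(1H-pyrrol-2-yl)-1,3-oxazol-5-yl]-4-methoxy-1H-indole, via N-desilylated carbamate 22 (not isolated)
Conditions: n-Bu4NF (1.1 equiv), THF, 0 °C; then K2CO3, MeOH, rt
Reagents that add atoms: none
Why: Fluoride cleaves the N–Si bond of the indole and carbonate-catalysed methanolysis then removes the acyl-like carbamate from the pyrrole nitrogen, a base-only deprotection chosen because acid could protodeiodinate the electron-rich 4-iodooxazole.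

**Compound list**
1 | 5-bromo-1-methoxy-2-methyl-3-nitrobenzene | COc1cc(Br)cc([N+](=O)[O-])c1C | starting material
2 | 5-bromo-2-(bromomethyl)-1-methoxy-3-nitrobenzene | COc1cc(Br)cc([N+](=O)[O-])c1CBr | intermediate
3 | 5-(4,4,5,5-tetramethyl-1,3,2-dioxaborolan-2-yl)-2-(triisopropylsilyl)-1,3-oxazole | CC(C)[Si](C(C)C)(C(C)C)c1ncc(B2OC(C)(C)C(C)(C)O2)o1 | starting material
4 | 5-[(4-bromo-2-methoxy-6-nitrophenyl)methyl]-2-(triisopropylsilyl)-1,3-oxazole | COc1cc(Br)cc([N+](=O)[O-])c1Cc1cnc([Si](C(C)C)(C(C)C)C(C)C)o1 | intermediate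
5 | 5-bromo-3-methoxy-2-{[2-(triisopropylsilyl)-1,3-oxazol-5-yl]methyl}aniline | COc1cc(Br)cc(N)c1Cc1cnc([Si](C(C)C)(C(C)C)C(C)C)o1 | intermediate
6 | N-(5-bromo-3-methoxy-2-{[2-(triisopropylsilyl)-1,3-oxazol-5-yl]methyl}phenyl)formamide | COc1cc(Br)cc(NC=O)c1Cc1cnc([Si](C(C)C)(C(C)C)C(C)C)o1 | intermediate
7 | 5-[(4-bromo-2-isocyano-6-methoxyphenyl)methyl]-2-(triisopropylsilyl)-1,3-oxazole | COc1cc(Br)cc([N+]#[C-])c1Cc1cnc([Si](C(C)C)(C(C)C)C(C)C)o1 | intermediate
8 | (4-bromo-2-isocyano-6-methoxyphenyl)[2-(triisopropylsilyl)-1,3-oxazol-5-yl]methyllithium (not isolated) | COc1cc(Br)cc([N+]#[C-])c1C([Li])c1cnc([Si](C(C)C)(C(C)C)C(C)C)o1 | intermediate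
9 | 6-bromo-2-lithio-4-methoxy-3-[2-(triisopropylsilyl)-1,3-oxazol-5-yl]-3H-indole (not isolated, C3 transient and unconfigured) | COc1cc(Br)cc2N=C([Li])C(c3cnc([Si](C(C)C)(C(C)C)C(C)C)o3)c12 | intermediate
10 | 6-bromo-1-lithio-4-methoxy-3-[2-(triisopropylsilyl)-1,3-oxazol-5-yl]indole (not isolated) | COc1cc(Br)cc2n([Li])cc(-c3cnc([Si](C(C)C)(C(C)C)C(C)C)o3)c12 | intermediate
11 | 6-bromo-4-methoxy-3-[2-(triisopropylsilyl)-1,3-oxazol-5-yl]-1H-indole | COc1cc(Br)cc2[nH]cc(-c3cnc([Si](C(C)C)(C(C)C)C(C)C)o3)c12 | intermediate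
12 | 6-bromo-4-methoxy-3-(1,3-oxazol-5-yl)-1H-indole | COc1cc(Br)cc2[nH]cc(-c3cnco3)c12 | intermediate
13 | sodium salt (N1) of 6-bromo-4-methoxy-3-(1,3-oxazol-5-yl)indole (not isolated) | COc1cc(Br)cc2n([Na])cc(-c3cnco3)c12 | intermediate
14 | 6-bromo-4-methoxy-3-(1,3-oxazol-5-yl)-1-(triisopropylsilyl)indole | COc1cc(Br)cc2n([Si](C(C)C)(C(C)C)C(C)C)cc(-c3cnco3)c12 | intermediate
15 | lithium (Z)-1-[6-bromo-4-methoxy-1-(triisopropylsilyl)indol-3-yl]-2-isocyanoethen-1-olate (not isolated) | [Li]O/C(=C\[N+]#[C-])c1cn([Si](C(C)C)(C(C)C)C(C)C)c2cc(Br)cc(OC)c12 | intermediate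
16 | 1-[6-bromo-4-methoxy-1-(triisopropylsilyl)indol-3-yl]-2-iodo-2-isocyanoethan-1-one (not isolated, racemic and transient) | O=C(C(I)[N+]#[C-])c1cn([Si](C(C)C)(C(C)C)C(C)C)c2cc(Br)cc(OC)c12 | intermediate
17 | 6-bromo-3-(4-iodo-1,3-oxazol-5-yl)-4-methoxy-1-(triisopropylsilyl)indole | COc1cc(Br)cc2n([Si](C(C)C)(C(C)C)C(C)C)cc(-c3ocnc3I)c12 | intermediate
18 | 6-bromo-3-(4-iodo-2-lithio-1,3-oxazol-5-yl)-4-methoxy-1-(triisopropylsilyl)indole (not isolated) | COc1cc(Br)cc2n([Si](C(C)C)(C(C)C)C(C)C)cc(-c3oc([Li])nc3I)c12 | intermediate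
19 | 6-bromo-3-(2,4-diiodo-1,3-oxazol-5-yl)-4-methoxy-1-(triisopropylsilyl)indole | COc1cc(Br)cc2n([Si](C(C)C)(C(C)C)C(C)C)cc(-c3oc(I)nc3I)c12 | intermediate
20 | [1-(tert-butoxycarbonyl)pyrrol-2-yl]boronic acid | CC(C)(C)OC(=O)n1cccc1B(O)O | starting material
21 | tert-butyl 2-{5-[6-bromo-4-methoxy-1-(triisopropylsilyl)indol-3-yl]-4-iodo-1,3-oxazol-2-yl}pyrrole-1-carboxylate | COc1cc(Br)cc2n([Si](C(C)C)(C(C)C)C(C)C)cc(-c3oc(-c4cccn4C(=O)OC(C)(C)C)nc3I)c12 | intermediate
22 | tert-butyl 2-[5-(6-bromo-4-methoxy-1H-indol-3-yl)-4-iodo-1,3-oxazol-2-yl]pyrrole-1-carboxylate (not isolated) | COc1cc(Br)cc2[nH]cc(-c3oc(-c4cccn4C(=O)OC(C)(C)C)nc3I)c12 | intermediate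
23 | 6-bromo-3-[4-iodo-2-(1H-pyrrol-2-yl)-1,3-oxazol-5-yl]-4-methoxy-1H-indole | COc1cc(Br)cc2[nH]cc(-c3oc(-c4ccc[nH]4)nc3I)c12 | target

Total step count: 12
Longest linear sequence: 12 steps (from 1 to 23; 3 and 20 enter as purchased partners)

**Three steps most likely to fail**

1. Step 6 (key step).
   - Risk: metalation of the arene next to bromine followed by elimination, addition of the amide base to the isocyanide carbon, or attack of the carbanion on a second isocyanide molecule.
   - Fallback: it sets out from 4 and comes back at 11, and it uses no strong base. The same methylene carbon, activated in 4 by the ortho-nitroarene and the oxazole, is condensed with tert-butoxybis(dimethylamino)methane (DMF, 100 °C). This should give the enamine 2-(4-bromo-2-methoxy-6-nitrophenyl)-N,N-dimethyl-2-[2-(triisopropylsilyl)-1,3-oxazol-5-yl]ethen-1-amine F1. Hydrogenation over sulfided Pt/C in EtOAc should reduce the nitro group to 2-(2-amino-4-bromo-6-methoxyphenyl)-N,N-dimethyl-2-[2-(triisopropylsilyl)-1,3-oxazol-5-yl]ethen-1-amine F2. F2 closes the ring at N1–C2 with loss of dimethylamine (Leimgruber–Batcho-type reductive cyclisation) to give 11.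

2. Step 2.
   - Risk: loss of chemoselectivity between the benzylic and the aryl C–Br bonds, protodeboronation of the heteroaryl boronate, hydrolysis of the benzylic bromide, or base-mediated alkylation of the acidic CH2 of the product.
   - Fallback: it sets out from 2 and comes back at 4, and it replaces the boron/aqueous-base manifold by an anhydrous, base-free organozinc coupling at room temperature. 2-(Triisopropylsilyl)-1,3-oxazole F3 is lithiated at C5 (n-BuLi, THF, −78 °C) to 5-lithio-2-(triisopropylsilyl)-1,3-oxazole F4. F4 is transmetalated with ZnCl2 to chloro[2-(triisopropylsilyl)-1,3-oxazol-5-yl]zinc F5. Negishi coupling of F5 with 2 (Pd(PPh3)4, THF, rt) should engage only the benzylic bromide and give 4.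

3. Step 9.
   - Risk: iodination at C2 instead of C4, or over-iodination, because the position of the ring-closed/ring-opened equilibrium of the metalated oxazole depends on the 5-substituent.
   - Fallback: it sets out from 11 and comes back at 17, and it metalates C4 directly while C2 is still blocked by silicon. Deprotonation of 11 with NaH gives the sodium salt of 6-bromo-4-methoxy-3-[2-(triisopropylsilyl)-1,3-oxazol-5-yl]indole F6. F6 is silylated with i-Pr3SiCl to 6-bromo-4-methoxy-1-(triisopropylsilyl)-3-[2-(triisopropylsilyl)-1,3-oxazol-5-yl]indole F7. Treatment with TMPMgCl·LiCl (TMP = 2,2,6,6-tetramethylpiperidin-1-yl; THF, −20 °C) should magnesiate the only free oxazole position to chloro{5-[6-bromo-4-methoxy-1-(triisopropylsilyl)indol-3-yl]-2-(triisopropylsilyl)-1,3-oxazol-4-yl}magnesium F8. Iodine converts F8 into 6-bromo-3-[4-iodo-2-(triisopropylsilyl)-1,3-oxazol-5-yl]-4-methoxy-1-(triisopropylsilyl)indole F9. Dilute aq HCl in THF then removes the more labile oxazole C2 silyl group and gives 17.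

**Further compounds**
F1 | step 6 | 2-(4-bromo-2-methoxy-6-nitrophenyl)-N,N-dimethyl-2-[2-(triisopropylsilyl)-1,3-oxazol-5-yl]ethen-1-amine | COc1cc(Br)cc([N+](=O)[O-])c1C(=CN(C)C)c1cnc([Si](C(C)C)(C(C)C)C(C)C)o1
F2 | step 6 | 2-(2-amino-4-bromo-6-methoxyphenyl)-N,N-dimethyl-2-[2-(triisopropylsilyl)-1,3-oxazol-5-yl]ethen-1-amine | COc1cc(Br)cc(N)c1C(=CN(C)C)c1cnc([Si](C(C)C)(C(C)C)C(C)C)o1
F3 | step 2 | 2-(triisopropylsilyl)-1,3-oxazole | CC(C)[Si](C(C)C)(C(C)C)c1ncco1
F4 | step 2 | 5-lithio-2-(triisopropylsilyl)-1,3-oxazole | CC(C)[Si](C(C)C)(C(C)C)c1ncc([Li])o1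
F5 | step 2 | chloro[2-(triisopropylsilyl)-1,3-oxazol-5-yl]zinc | CC(C)[Si](C(C)C)(C(C)C)c1ncc([Zn]Cl)o1
F6 | step 9 | sodium salt of 6-bromo-4-methoxy-3-[2-(triisopropylsilyl)-1,3-oxazol-5-yl]indole | COc1cc(Br)cc2n([Na])cc(-c3cnc([Si](C(C)C)(C(C)C)C(C)C)o3)c12
F7 | step 9 | 6-bromo-4-methoxy-1-(triisopropylsilyl)-3-[2-(triisopropylsilyl)-1,3-oxazol-5-yl]indole | COc1cc(Br)cc2n([Si](C(C)C)(C(C)C)C(C)C)cc(-c3cnc([Si](C(C)C)(C(C)C)C(C)C)o3)c12
F8 | step 9 | chloro{5-[6-bromo-4-methoxy-1-(triisopropylsilyl)indol-3-yl]-2-(triisopropylsilyl)-1,3-oxazol-4-yl}magnesium | COc1cc(Br)cc2n([Si](C(C)C)(C(C)C)C(C)C)cc(-c3oc([Si](C(C)C)(C(C)C)C(C)C)nc3[Mg]Cl)c12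
F9 | step 9 | 6-bromo-3-[4-iodo-2-(triisopropylsilyl)-1,3-oxazol-5-yl]-4-methoxy-1-(triisopropylsilyl)indole | COc1cc(Br)cc2n([Si](C(C)C)(C(C)C)C(C)C)cc(-c3oc([Si](C(C)C)(C(C)C)C(C)C)nc3I)c12
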